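Ring A (the hydroxy-acid ring; C1 carboxyl, C2 heptyl, C4 ether oxygen, C6 hydroxyl) carries the 1,3-dioxygen pattern of a vinylketene acetal next to the carboxyl/alkyl pair of a 2-alkynoate. It is therefore built last, on a finished ring B: the 3-aryloxy-1-methoxy-1-silyloxybutadiene, whose aryloxy group is ring B, adds across methyl dec-2-ynoate, forming C1–C6 and C2–C3, and the adduct aromatises by loss of methanol and the silyl group. One operation thus delivers the complete diaryl ether with the O–C4 bond never made by a coupling. The diene is the O-silyl ketene acetal of a β-aryloxycrotonate, obtained from the ring B salicylate and methyl but-2-ynoate. Hydrolysis of both methyl esters ends the route.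

Key step: step 8

Remark: the target has no stereocentre and no stereogenic double bond, so it is achiral and there is no enantiomer to select. The transient stereocentres of 5, 6, 7 and 17 are racemic and vanish on aromatisation. Ring A is numbered C1 (carboxyl-bearing), C2 (heptyl), C3 (H), C4 (aryloxy), C5 (H), C6 (hydroxyl).

Step 1
Reactants: 1 octanal; 2 1-(triphenyl-λ5-phosphanylidene)propan-2-one
Product: 3 (E)-undec-3-en-2-one
Conditions: CH2Cl2, reflux
Reagents that add atoms: none
Why: Wittig olefination with a ketone-stabilised ylide, which reacts cleanly with the unhindered aldehyde and should give the E-enone; no stereocentre is formed.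

Step 2
Reactants: 3 (E)-undec-3-en-2-one; 4 dimethyl malonate
Product: 6 methyl 6-heptyl-2,4-dioxocyclohexane-1-carboxylate (racemic; keto–enol mixture), via Michael adduct 5 (not isolated)
Conditions: NaOMe (1.2 equiv), MeOH, reflux; then aq. HCl, 0 °C
Reagents that add atoms: none
Why: Michael addition of the malonate anion to the enone and intramolecular Claisen (Dieckmann-type) acylation of the methyl-ketone enolate by one malonate ester close the dioxocyclohexane ring, the standard entry to 5-alkylresorcinol precursors; the two stereocentres are racemic and are erased in step 3.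

Step 3
Reactants: 6 methyl 6-heptyl-2,4-dioxocyclohexane-1-carboxylate
Product: 8 methyl 2-heptyl-4,6-dihydroxybenzoate, via bromodione 7 (not isolated)
Conditions: Br2 (1.0 equiv), DMF, 0 °C; then 80 °C
Reagents that add atoms: none
Why: Oxidative aromatisation by bromination of the 1,3-dione at C3 and thermal loss of two HBr (1,4-dehydrobromination through the keto-ester enol, then enolisation), as established for the 6-pentyl homologue; one equivalent of bromine at 0 °C limits nuclear bromination.

Step 4
Reactants: 8 methyl 2-heptyl-4,6-dihydroxybenzoate
Product: 9 methyl 2-heptyl-6-hydroxy-4-methoxybenzoate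
Conditions: MeI (1.05 equiv), K2CO3 (1.1 equiv), acetone, rt
Reagents that add atoms: iodomethane, CI
Why: Williamson methylation should take only the 4-OH, which is the more acidic (para to the ester) and unhindered phenol, while the 6-OH is held in a hydrogen bond to the ester carbonyl, as in the mono-methylation of orsellinates.

Step 5
Reactants: 9 methyl 2-heptyl-6-hydroxy-4-methoxybenzoate; 10 methyl but-2-ynoate
Product: 11 methyl 2-heptyl-4-methoxy-6-{[(2E)-4-methoxy-4-oxobut-2-en-2-yl]oxy}benzoate
Conditions: 10 (1.5 equiv), Cs2CO3 (0.2 equiv), DMF, 70 °C
Reagents that add atoms: none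
Why: Base-catalysed oxa-Michael addition of the phenoxide to the β-carbon of the ynoate gives the β-aryloxy enoate, and reversible addition–elimination of phenoxide under these conditions should settle the double bond in the more stable E form (aryloxy trans to the ester, methyl cis to it), which is the geometry needed for γ-deprotonation; the di-ortho-substituted ring B ester is inert.

Step 6
Reactants: 12 non-1-yne
Product: 14 methyl dec-2-ynoate, via lithium nonynide 13 (not isolated)
Conditions: n-BuLi (1.05 equiv), THF, −78 °C; then ClCO2Me, −78 → 0 °C
Reagents that add atoms: methyl chloroformate, COC(=O)Cl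
Why: Deprotonation of the terminal alkyne and C-acylation of the lithium acetylide with a chloroformate is the standard preparation of 2-alkynoates.

Step 7
Reactants: 11 methyl 2-heptyl-4-methoxy-6-{[(2E)-4-methoxy-4-oxobut-2-en-2-yl]oxy}benzoate
Product: 16 methyl 2-heptyl-4-methoxy-6-{[4-methoxy-4-(trimethylsilyloxy)buta-1,3-dien-2-yl]oxy}benzoate, via lithium dienolate 15 (not isolated)
Conditions: LDA (1.05 equiv), THF, −78 °C; then TMSCl (1.3 equiv), −78 °C → rt; pentane, filtration under Ar; used crude at once
Reagents that add atoms: chlorotrimethylsilane, C[Si](C)(C)Cl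
Why: Kinetic γ-deprotonation of the (E)-β-aryloxycrotonate (methyl cis to the coordinating ester carbonyl) and O-silylation of the dienolate is the way β-methoxycrotonates are turned into 1,3-dioxygenated silyl dienes; with one equivalent of LDA at −78 °C the much more acidic vinylogous ester position should be taken in preference to the benzylic CH2 of ring B, and the non-enolisable, shielded ring B ester does not react with the amide base.

Step 8
Reactants: 16 methyl 2-heptyl-4-methoxy-6-{[4-methoxy-4-(trimethylsilyloxy)buta-1,3-dien-2-yl]oxy}benzoate; 14 methyl dec-2-ynoate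
Product: 19 methyl 2-heptyl-4-[3-heptyl-5-methoxy-2-(methoxycarbonyl)phenoxy]-6-hydroxybenzoate, via cycloadduct 17 (not isolated), via aryl silyl ether 18 (not isolated)
Conditions: 14 (3 equiv), neat, trace BHT, 130 °C, sealed tube, Ar; then 1 M HCl, THF, rt
Reagents that add atoms: none
Why: The electron-rich diene (HOMO raised by the two ketene acetal oxygens and the aryloxy group, largest coefficient at the CH2 terminus) adds to the ester-polarised alkyne in a normal-demand, asynchronous [4+2] cycloaddition in which the CH2–Cβ bond (ring A C3–C2) leads and the ketene acetal carbon–Cα bond (C6–C1) follows; the stepwise limit, vinylogous Mukaiyama–Michael addition then closure of the allenoate carbon onto the silyl oxocarbenium carbon, gives the same adduct. The closest known reaction type is the Diels–Alder benzannulation of 1-alkoxy-1-silyloxy-3-oxybutadienes with 2-alkynoates, which gives 6-alkylresorcylates. Ring A is the only ring closed, as a six-membered carbocycle formed in the cycloaddition itself (four diene carbons plus two alkyne carbons), and cyclohexa-1,4-diene ketal 17 should then aromatise by thermal 1,4-loss of methanol to silyl ether 18, which the acidic work-up cleaves to the hydrogen-bonded phenol. No stereocentre survives, since the ketal carbon of 17 is formed racemic and becomes C6 of the arene. The step needs regioselectivity (CH2 terminus to the heptyl-bearing β-carbon), which is secured because the 1-oxy and 3-oxy donors of the diene direct in the same sense (ester ortho to the ketene acetal carbon, para to the aryloxy carbon) and the ester polarises the alkyne towards attack at Cβ. The aryloxy oxygen sits on diene C3 (ring A C4) as a vinyl ether with no elimination pathway, so the diaryl ether passes through unchanged, and the ring B ester is a thermal spectator.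

Step 9
Reactants: 19 methyl 2-heptyl-4-[3-heptyl-5-methoxy-2-(methoxycarbonyl)phenoxy]-6-hydroxybenzoate
Product: 20 2-(4-carboxy-3-heptyl-5-hydroxyphenoxy)-6-heptyl-4-methoxybenzoic acid
Conditions: KOH (10 equiv), DMSO–H2O 4:1, 90 °C; then 1 M HCl, 0 °C
Reagents that add atoms: potassium hydroxide, [K+].[OH-]
Why: Saponification (BAc2) by poorly solvated hydroxide in aqueous DMSO is the usual way to open di-ortho-substituted methyl benzoates; the diaryl ether and the aryl methyl ether are inert to hydroxide, the carboxylate salts resist decarboxylation in base, and cold acidification should release the diacid.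

Compound list
1 | octanal | CCCCCCCC=O | starting material
2 | 1-(triphenyl-λ5-phosphanylidene)propan-2-one | CC(=O)C=P(c1ccccc1)(c1ccccc1)c1ccccc1 | starting material
3 | (E)-undec-3-en-2-one | CCCCCCC/C=C/C(C)=O | intermediate
4 | dimethyl malonate | COC(=O)CC(=O)OC | starting material
5 | dimethyl 2-(2-oxoundecan-4-yl)propanedioate (Michael adduct, racemic) | CCCCCCCC(CC(C)=O)C(C(=O)OC)C(=O)OC | intermediate (not isolated)
6 | methyl 6-heptyl-2,4-dioxocyclohexane-1-carboxylate (racemic, diastereomer and keto–enol mixture) | CCCCCCCC1CC(=O)CC(=O)C1C(=O)OC | intermediate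
7 | methyl 3-bromo-6-heptyl-2,4-dioxocyclohexane-1-carboxylate (bromodione, stereoisomer mixture) | CCCCCCCC1CC(=O)C(Br)C(=O)C1C(=O)OC | intermediate (not isolated)
8 | methyl 2-heptyl-4,6-dihydroxybenzoate | CCCCCCCc1cc(O)cc(O)c1C(=O)OC | intermediate
9 | methyl 2-heptyl-6-hydroxy-4-methoxybenzoate | CCCCCCCc1cc(OC)cc(O)c1C(=O)OC | intermediate
10 | methyl but-2-ynoate | CC#CC(=O)OC | starting material
11 | methyl 2-heptyl-4-methoxy-6-{[(2E)-4-methoxy-4-oxobut-2-en-2-yl]oxy}benzoate | C/C(Oc1cc(OC)cc(CCCCCCC)c1C(=O)OC)=C\C(=O)OC | intermediate
12 | non-1-yne | CCCCCCCC#C | starting material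
13 | lithium non-1-yn-1-ide | [Li]C#CCCCCCCC | intermediate (not isolated)
14 | methyl dec-2-ynoate | CCCCCCCC#CC(=O)OC | intermediate
15 | lithium dienolate of 11 (lithium 3-aryloxy-1-methoxybuta-1,3-dien-1-olate; aryl = ring B) | C=C(Oc1cc(OC)cc(CCCCCCC)c1C(=O)OC)C=C(OC)O[Li] | intermediate (not isolated)
16 | methyl 2-heptyl-4-methoxy-6-{[4-methoxy-4-(trimethylsilyloxy)buta-1,3-dien-2-yl]oxy}benzoate (ketene acetal geometry not controlled, without consequence) | C=C(Oc1cc(OC)cc(CCCCCCC)c1C(=O)OC)C=C(OC)O[Si](C)(C)C | intermediate
17 | methyl 2-heptyl-4-[3-heptyl-5-methoxy-2-(methoxycarbonyl)phenoxy]-6-methoxy-6-(trimethylsilyloxy)cyclohexa-1,4-diene-1-carboxylate (cycloadduct, racemic) | CCCCCCCC1=C(C(=O)OC)C(OC)(O[Si](C)(C)C)C=C(Oc2cc(OC)cc(CCCCCCC)c2C(=O)OC)C1 | intermediate (not isolated)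
18 | methyl 2-heptyl-4-[3-heptyl-5-methoxy-2-(methoxycarbonyl)phenoxy]-6-(trimethylsilyloxy)benzoate | CCCCCCCc1cc(Oc2cc(OC)cc(CCCCCCC)c2C(=O)OC)cc(O[Si](C)(C)C)c1C(=O)OC | intermediate (not isolated)
19 | methyl 2-heptyl-4-[3-heptyl-5-methoxy-2-(methoxycarbonyl)phenoxy]-6-hydroxybenzoate | CCCCCCCc1cc(Oc2cc(OC)cc(CCCCCCC)c2C(=O)OC)cc(O)c1C(=O)OC | intermediate
20 | 2-(4-carboxy-3-heptyl-5-hydroxyphenoxy)-6-heptyl-4-methoxybenzoic acid | CCCCCCCc1cc(Oc2cc(OC)cc(CCCCCCC)c2C(=O)O)cc(O)c1C(=O)O | target

Total step count: 9. Longest linear sequence: 8 steps (1, 2, 3, 4, 5, 7, 8, 9); step 6 is a one-step side branch.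

Steps most likely to fail

Step 8. The cycloaddition to an unactivated internal ynoate may be slow, so that the crude silyl ketene acetal is lost first by hydrolysis back to 11 or by silyl migration. Some adduct may also lose silanol instead of methanol and end as the 6-O-methyl ether. Fallback: setting out from 9, O-triflation (Tf2O, pyridine, CH2Cl2, 0 °C) should give methyl 2-heptyl-4-methoxy-6-{[(trifluoromethyl)sulfonyl]oxy}benzoate F1. Palladium-catalysed C–O cross-coupling of F1 with resorcylate 8 (Pd(OAc)2, tBuXPhos, K3PO4, toluene, 100 °C) should arylate the free, more acidic 4-OH of 8 in preference to the chelated 6-OH, and so returns to the route at 19. The ether bond is then made by coupling at ring B instead of by building ring A, and steps 5, 7 and 8 are bypassed.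

Step 5. Conjugate addition of the hydrogen-bonded, ortho-substituted phenoxide to the β-methyl ynoate may be sluggish, with the ynoate consumed by oligomerisation, or the double bond may not equilibrate fully to the E form. Fallback: setting out from 10, hydroiodination (NaI, AcOH, 110 °C) should give methyl (2Z)-3-iodobut-2-enoate F2. Addition–elimination of the phenoxide of 9 on F2 (Cs2CO3, DMF, 60 °C, with CuI/N,N-dimethylglycine if needed) then replaces iodide at an sp2 carbon already at the right oxidation level, and under the equilibrating basic conditions should come back to the route at 11.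

Step 9. Saponification of the two shielded esters may stop at a mono-ester, or the salicylic acid unit of ring A may decarboxylate if the acidified mixture warms. Fallback: setting out from 19, lithium propane-1-thiolate in HMPA at rt attacks the ester methyl carbons (SN2, alkyl–oxygen cleavage), a process indifferent to the ortho substituents and too mild to touch the aryl methyl ether. Cold acidification then comes back to the route at 20; no new compound is made (F0).

Further compounds
F1 | step 8 | methyl 2-heptyl-4-methoxy-6-{[(trifluoromethyl)sulfonyl]oxy}benzoate | CCCCCCCc1cc(OC)cc(OS(=O)(=O)C(F)(F)F)c1C(=O)OC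
F2 | step 5 | methyl (2Z)-3-iodobut-2-enoate | C/C(I)=C/C(=O)OC
F0 | step 9 | none | none
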